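After 90.0 min Tuesday's flask has 0.4% of its substrate left, and after 90.0 min Saturday's has 0.3%, so you can read both as ended.

| setting | Tuesday's | Saturday's | ochre | red | amber |
|---|---|---|---|---|---|
| substrate | 0.067 M | 0.21 M | 0.080 M | 0.15 M | 0.30 M |
| partner | 0.195 M (in portions, 2) | 0.195 M (in portions, 2) | 0.195 M (in portions, 2) | 0.195 M (in portions, 2) | 0.195 M (in portions, 2) |
| remark | run made earlier; portions every 80 s | run made earlier; portions every 80 s | the portions of partner follow each other after 80 s, the first at the start | the portions of partner follow each other after 80 s, the first at the start | the portions of partner follow each other after 80 s, the first at the start |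
| time |  |  | 1.5 h | 1.5 h | 1.5 h |

| run | time / min | target / % | substrate / % |
|---|---|---|---|
| Tuesday's | 25.0 | 40.0 | 11.4 |
| Tuesday's | 50.0 | 51.8 | 1.0 |
| Tuesday's | 60.0 | 52.2 | 0.6 |
| Tuesday's | 90.0 | 52.8 | 0.4 |
| Saturday's | 8.00 | 4.6 | 48.5 |
| Saturday's | 15.0 | 11.8 | 26.5 |
| Saturday's | 40.0 | 22.6 | 2.9 |
| Saturday's | 90.0 | 25.9 | 0.3 |

(readings scatter by 0.3 percentage points)

* [target] at the end for ochre, red, amber, in this order
* how that number moves from the first to the last of them (falls, then rises / hardly changes / rises all the way / rises, then falls / falls all the way)

- "hardly changes" means that all values lie within two and a half points (for a concentration: within two and a half percent of the largest)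
- a step back or a flat step of under half a percent of the largest counts as no turn

Two numbers here don't seem to go together. Read from one point each, the fraction of substrate left falls at 0.0869 min⁻¹ on Tuesday's flask and 0.0885 min⁻¹ on Saturday's, about the same pace, although Saturday's charge is 3.13 times Tuesday's. Yet the target at the end is 52.8% of the charge on Tuesday's flask and only 25.9%, about half, on Saturday's.

Work with the fraction of the charge that stands as target at the end. The substrate's own pace reads about the same at both charges, so I place the cost in some later step. My assumption, which two runs can't test, is that with partner held at 0.195 M each equal step in the charged c(substrate) multiplies that fraction by the same factor. Read from these two end readings, the step in the charged c(substrate) that cuts the fraction by a factor of 2 is then 0.139 M, the halving charge. The c(target) at the end is the charged c(substrate) times that fraction, so on this assumption it climbs up to a charge of the halving charge divided by the natural log of 2, which is 0.201 M, and sinks beyond. Starting from Tuesday's reading, I reckon 0.0396 M, 0.0524 M and 0.0496 M, so amber ends lower than red.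

The forecast gives 0.038 M, 0.048 M and 0.06 M, so its row rises all the way: “Absolute target should therefore keep rising, but sublinearly”. It parts from my reckoning at amber, where it stands higher.

The flasks give 0.0391 M, 0.0516 M and 0.0461 M: the row rises, then falls, turning at 0.20 M.

    substrate ⇌ open intermediate (K = 2.29, k = 0.00168 s⁻¹)
    partner → second intermediate (k = 9.38 × 10⁻⁴ s⁻¹)
    open intermediate + second intermediate → target (k = 0.0180 M⁻¹ s⁻¹)
    2 open intermediate → homo product (k = 5.78 × 10⁻⁴ M⁻¹ s⁻¹)
    substrate + target → side product (k = 0.0360 M⁻¹ s⁻¹)

Starting from ochre's 48.8% as target, the halving charge gives 34.5% for red, which holds 34.4%, and 16.3% for amber, which holds 15.4%. In amber, up to 0.750 h, open intermediate and second intermediate made target while substrate joined target to give side product, which counts as two in its percentage; at that time side product stood at 67.2% against 14.2% target, with 2.95% substrate left. By 1.50 h substrate was down to 0.272%, side product had reached 76.6%, and target stood at 15.4%.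

All runs are simulated with made-up constants.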